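**Plan**
- Retrosynthesis: first the three benzylic C–O bonds of the protecting groups. Then three ring A C–C bonds: aryl-ether carbon to carbonyl-bearing carbon, and each methoxyethyne carbon to one methyl-bearing carbon. This opens ring A and the seven-membered ring C together, giving a ring B diyne and methoxyethyne. Last the ynoate C–O, ynol ether O–C and acetal C–O bonds.
- Enabling feature: in the pentasubstituted benzene ring A, the aryl-ether carbon and its neighbour carrying the ester carbonyl also belong to the seven-membered lactone ring C. A prop-1-ynyl ether on one ring B oxygen, a but-2-ynoate on the next and methoxyethyne therefore supply all six ring A carbons.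
- Forward: ring B is built substituent by substituent from methyl 2,4-dihydroxybenzoate, its lactone ring is closed as a pseudo-ester acetal, rings A and C then form in one step, and one hydrogenolysis ends the route.
- Stereochemistry: the only stereocentre (lactol carbon, R) comes from chromatographic separation of the diastereomeric (S)-1-phenylethyl acetals, done after the neighbouring phenol oxygen is capped. The auxiliary is finally cleaved at its own benzylic carbon, so the acetal carbon is untouched.

Key step: step 16

Assumption: the lactol carbon (R) of the target is taken to hold its configuration under neutral, aprotic conditions; acid or base would equilibrate it through the open formyl acid, so it stays an acetal until the last, neutral step.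

**Step 1**
Reactants: 1 methyl 2,4-dihydroxybenzoate
Product: 2 methyl 3-formyl-2,4-dihydroxybenzoate
Conditions: hexamethylenetetramine (2 equiv), CF3CO2H, 90 °C; then 1 M aq. HCl, 60 °C
Reagents that add atoms: hexamethylenetetramine, C1N2CN3CN1CN(C2)C3; water, O
Why: Duff formylation, in which the iminium ion is delivered ortho to the free 4-hydroxyl and should prefer C3, the carbon between the two hydroxyls that bond fixation in the hydrogen-bonded salicylate makes most enol-like; any 5-formyl isomer is to be removed by crystallisation or chromatography.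

**Step 2**
Reactants: 2 methyl 3-formyl-2,4-dihydroxybenzoate
Product: 3 methyl 3-formyl-2,4-dihydroxy-5-iodobenzoate
Conditions: N-iodosuccinimide (1.05 equiv), TsOH·H2O (10 mol%), MeCN, rt
Reagents that add atoms: N-iodosuccinimide, O=C1CCC(=O)N1I
Why: Electrophilic aromatic iodination, for which C5 is the only remaining position activated by both hydroxyls (ortho to one, para to the other).

**Step 3**
Reactants: 3 methyl 3-formyl-2,4-dihydroxy-5-iodobenzoate
Product: 4 methyl 3-formyl-2-hydroxy-5-iodo-4-(prop-2-enyloxy)benzoate
Conditions: allyl bromide (1.1 equiv), K2CO3 (1.1 equiv), DMF, rt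
Reagents that add atoms: allyl bromide, C=CCBr
Why: Williamson etherification, expected at the 4-hydroxyl because it is the more acidic one (para to the ester, ortho to formyl and iodine) while the 2-hydroxyl stays locked in its hydrogen bond to the ester carbonyl, as is usual for 2,4-dihydroxyaryl carbonyl compounds.

**Step 4**
Reactants: 4 methyl 3-formyl-2-hydroxy-5-iodo-4-(prop-2-enyloxy)benzoate
Product: 5 methyl 2-hydroxy-3-(hydroxymethyl)-5-iodo-4-(prop-2-enyloxy)benzoate
Conditions: NaBH4, MeOH/THF, 0 °C
Reagents that add atoms: none
Why: Chemoselective NaBH4 reduction of the aldehyde, which is far more electrophilic than the hydrogen-bonded methyl ester and leaves the aryl iodide and allyl ether alone.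

**Step 5**
Reactants: 5 methyl 2-hydroxy-3-(hydroxymethyl)-5-iodo-4-(prop-2-enyloxy)benzoate
Product: 6 methyl 2-(benzyloxy)-3-[(benzyloxy)methyl]-5-iodo-4-(prop-2-enyloxy)benzoate
Conditions: NaH (2.4 equiv), BnBr (2.5 equiv), Bu4NI (cat.), DMF, 0 °C to rt
Reagents that add atoms: benzyl bromide, BrCc1ccccc1
Why: Double Williamson benzylation, in which NaH forms the phenoxide and the primary alkoxide and both are capped by benzyl bromide before the alkoxide can attack an ester.

**Step 6**
Reactants: 6 methyl 2-(benzyloxy)-3-[(benzyloxy)methyl]-5-iodo-4-(prop-2-enyloxy)benzoate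
Product: 9 methyl 2-(benzyloxy)-3-[(benzyloxy)methyl]-5-hydroxy-4-(prop-2-enyloxy)benzoate, via arylmagnesium chloride 7 (not isolated), via dimethyl arylboronate 8 (not isolated)
Conditions: iPrMgCl·LiCl (1.15 equiv), THF, −30 °C; B(OMe)3 (2 equiv), −30 to 0 °C; then AcOH, 30% aq. H2O2, 0 °C to rt
Reagents that add atoms: hydrogen peroxide, OO
Why: Iodine–magnesium exchange is fast for an aryl iodide next to an alkoxy group and tolerates the hindered ester at −30 °C, and borylation followed by boronate oxidation (aryl shift from boron to oxygen) gives the phenol without touching the allyl or benzyl ethers.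

**Step 7**
Reactants: 9 methyl 2-(benzyloxy)-3-[(benzyloxy)methyl]-5-hydroxy-4-(prop-2-enyloxy)benzoate
Product: 10 methyl 2-(benzyloxy)-3-[(benzyloxy)methyl]-6-formyl-5-hydroxy-4-(prop-2-enyloxy)benzoate
Conditions: MgCl2 (2 equiv), Et3N (4 equiv), paraformaldehyde (6 equiv), MeCN, 80 °C
Reagents that add atoms: formaldehyde (as paraformaldehyde), C=O
Why: Magnesium-mediated ortho-formylation of phenols (Casnati–Skattebøl reaction), in which the magnesium phenoxide delivers formaldehyde to its only free ortho position C6 and a second formaldehyde oxidises the benzylic alkoxide, a sequence precedented next to the ester in 3-hydroxybenzoates.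

**Step 8**
Reactants: 11 acetaldehyde
Product: 12 1,1-dibromoprop-1-ene
Conditions: CBr4 (1 equiv), PPh3 (2 equiv), CH2Cl2, 0 °C; distillation
Reagents that add atoms: carbon tetrabromide, BrC(Br)(Br)Br
Why: Ramirez dibromo-olefination (first stage of the Corey–Fuchs sequence), a Wittig reaction of the ylide Ph3P=CBr2 with the aldehyde.

**Step 9**
Reactants: 10 methyl 2-(benzyloxy)-3-[(benzyloxy)methyl]-6-formyl-5-hydroxy-4-(prop-2-enyloxy)benzoate; 12 1,1-dibromoprop-1-ene
Product: 13 methyl 2-(benzyloxy)-3-[(benzyloxy)methyl]-5-{[(1Z)-1-bromoprop-1-enyl]oxy}-6-formyl-4-(prop-2-enyloxy)benzoate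
Conditions: 12 (1.5 equiv), CuI (10 mol%), 2,2'-bipyridine (20 mol%), K3PO4 (2 equiv), toluene, 110 °C, sealed tube
Reagents that add atoms: 1,1-dibromoprop-1-ene 12, CC=C(Br)Br
Why: Copper-catalysed Ullmann-type C–O coupling of a phenol with a 1,1-dibromoalkene, which replaces the less hindered bromine trans to the methyl group and leaves the Z bromoenol ether; it is run before the pseudo-ester exists because a phenoxide ortho to an acetal carbon could expel the lactone carboxylate.

**Step 10**
Reactants: 13 methyl 2-(benzyloxy)-3-[(benzyloxy)methyl]-5-{[(1Z)-1-bromoprop-1-enyl]oxy}-6-formyl-4-(prop-2-enyloxy)benzoate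
Product: 14 racemic 7-(benzyloxy)-6-[(benzyloxy)methyl]-4-{[(1Z)-1-bromoprop-1-enyl]oxy}-3-hydroxy-5-(prop-2-enyloxy)-2-benzofuran-1(3H)-one
Conditions: LiOH·H2O (2.5 equiv), THF/H2O, 0 °C; then 1 M aq. HCl to pH 3, 0 °C
Reagents that add atoms: lithium hydroxide, [Li+].[OH-]
Why: Saponification assisted by the neighbouring formyl group (its hydrate anion attacks the ester), after which the 2-formylbenzoic acid closes to the racemic 3-hydroxyphthalide by ring–chain tautomerism, while the bromoenol ether is inert to cold hydroxide and brief dilute acid.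

**Step 11**
Reactants: 14 racemic lactol; 15 (S)-1-phenylethanol
Product: 16 7-(benzyloxy)-6-[(benzyloxy)methyl]-4-{[(1Z)-1-bromoprop-1-enyl]oxy}-3-[(1S)-1-phenylethoxy]-5-(prop-2-enyloxy)-2-benzofuran-1(3H)-one as the mixture of its two C3 epimers
Conditions: 15 (3 equiv), PPTS (10 mol%), benzene, 4 Å molecular sieves, 70 °C
Reagents that add atoms: (S)-1-phenylethanol 15, C[C@H](O)c1ccccc1
Why: Acid-catalysed pseudo-ester (cyclic acetal) formation through the lactol oxocarbenium ion, mild enough to spare the electron-poor bromoenol ether; the acetal centre is not controlled here and both C3 epimers are carried on, while the carbinol centre of the auxiliary takes no part in bond making and stays S.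

**Step 12**
Reactants: 16 mixture of C3 epimers
Product: 17 (3R)-7-(benzyloxy)-6-[(benzyloxy)methyl]-3-[(1S)-1-phenylethoxy]-5-(prop-2-enyloxy)-4-(prop-1-ynyloxy)-2-benzofuran-1(3H)-one
Conditions: NaN(SiMe3)2 (1.3 equiv), THF, −78 to −40 °C; then chromatography on silica to separate the C3 epimers
Reagents that add atoms: none
Why: E2 dehydrobromination by a bulky non-nucleophilic amide base (the vinylic hydrogen is anti to bromine in the Z isomer) should give the aryl ynol ether without opening the lactone, and since the C4 oxygen is now capped and no later step is acidic or basic at C3, the two diastereomeric ynol ethers are separated here, which fixes the R acetal carbon of 17 and removes the 3S epimer.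

**Step 13**
Reactants: 17 (3R) ynol ether
Product: 18 (3R)-7-(benzyloxy)-6-[(benzyloxy)methyl]-5-hydroxy-3-[(1S)-1-phenylethoxy]-4-(prop-1-ynyloxy)-2-benzofuran-1(3H)-one
Conditions: Pd(PPh3)4 (5 mol%), N-methylaniline (3 equiv), THF, rt
Reagents that add atoms: none
Why: Tsuji–Trost deallylation, in which zerovalent palladium ionises the aryl allyl ether and N-methylaniline traps the allyl fragment under neutral conditions that spare the ynol ether, benzyl ethers and pseudo-ester; the phenol is to be acylated at once because a free hydroxyl next to an ynol ether could add across it on standing.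

**Step 14**
Reactants: 18 phenol; 19 but-2-ynoic acid
Product: 20 (3R)-7-(benzyloxy)-6-[(benzyloxy)methyl]-1-oxo-3-[(1S)-1-phenylethoxy]-4-(prop-1-ynyloxy)-1,3-dihydro-2-benzofuran-5-yl but-2-ynoate
Conditions: 19 (1.5 equiv) and DCC (1.6 equiv) premixed in CH2Cl2, 0 °C, 15 min; then 18, DMAP (10 mol%), 0 °C
Reagents that add atoms: but-2-ynoic acid 19, CC#CC(=O)O
Why: Steglich esterification, in which the acid is first consumed by the carbodiimide so that little free acid is left to add across the ynol ether, and DMAP then relays the acyl group to the hindered phenol at 0 °C without affecting the acetal carbon.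

**Step 15**
Reactants: 21 chloroacetaldehyde dimethyl acetal
Product: 23 methoxyethyne, via sodium methoxyethynide 22 (not isolated)
Conditions: NaNH2 (3 equiv), liquid NH3, −33 °C; then cold sat. aq. NH4Cl; distillation into cold CH2Cl2
Reagents that add atoms: none
Why: Base-induced double elimination (loss of HCl, then of methanol) gives the sodium alkynide, whose protonation liberates the volatile alkoxyalkyne, the standard preparation of alkoxyacetylenes.

**Step 16**
Reactants: 20 ring B diyne; 23 methoxyethyne
Product: 24 protected depsidone (ring B phenol and hydroxymethyl as benzyl ethers; lactol as its R-configured (S)-1-phenylethyl acetal; ring A with methoxy and two methyl groups)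
Conditions: [Rh(cod)2]BF4 (10 mol%), rac-BINAP (10 mol%), CH2Cl2, H2 (1 atm) then argon; 20 and 23 (5 equiv) added by syringe pump, rt
Reagents that add atoms: methoxyethyne 23, COC#C
Why: Proposed new method: the cationic monovalent rhodium–BINAP complex should couple two of the alkynes oxidatively to a rhodacyclopentadiene, insert the third and release ring A by reductive elimination; the closest known reaction type is the cationic rhodium/bisphosphine-catalysed [2+2+2] cycloaddition of tethered 1,6- and 1,7-diynes with monoalkynes, which accepts ynoates and aryl ynol ethers, and the extension is the five-atom catechol tether that must deliver a seven-membered ring. Ring A is closed by [2+2+2] benzannulation, each alkyne supplying two adjacent ring carbons. Ring C is closed in the same event by the bond between the oxygen-bearing ynol ether carbon and the carbonyl-bearing ynoate carbon, a seven-membered closure helped by the planar ortho-phenylene unit that holds both alkynes side by side. No stereocentre is formed, and the acetal carbon is a spectator under these neutral conditions. The selectivity required is the orientation of methoxyethyne, expected from head-to-tail matching of polarised partners: its electron-rich unsubstituted carbon bonds to the electrophilic methyl-bearing carbon of the ynoate, which obliges its methoxy-bearing carbon to bond to the methyl-bearing carbon of the ynol ether. Slow addition of both components is meant to suppress homotrimerisation of the alkoxyalkyne and oligomerisation of the diyne.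

**Step 17**
Reactants: 24 protected depsidone
Product: 25 target depsidone CNP0321962.1 (R lactol)
Conditions: H2 (1 atm), 10% Pd/C, EtOAc, rt
Reagents that add atoms: none
Why: Catalytic hydrogenolysis cleaves the two O–CH2Ph bonds and the O–CH(CH3)Ph bond at the benzylic carbon of the auxiliary, so no bond to the acetal carbon is broken and its R configuration should pass unchanged into the lactol under neutral, aprotic conditions.

**Compound list**
1 | methyl 2,4-dihydroxybenzoate | COC(=O)c1ccc(O)cc1O | starting material
2 | methyl 3-formyl-2,4-dihydroxybenzoate | COC(=O)c1ccc(O)c(C=O)c1O | intermediate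
3 | methyl 3-formyl-2,4-dihydroxy-5-iodobenzoate | COC(=O)c1cc(I)c(O)c(C=O)c1O | intermediate
4 | methyl 3-formyl-2-hydroxy-5-iodo-4-(prop-2-enyloxy)benzoate | COC(=O)c1cc(I)c(OCC=C)c(C=O)c1O | intermediate
5 | methyl 2-hydroxy-3-(hydroxymethyl)-5-iodo-4-(prop-2-enyloxy)benzoate | COC(=O)c1cc(I)c(OCC=C)c(CO)c1O | intermediate
6 | methyl 2-(benzyloxy)-3-[(benzyloxy)methyl]-5-iodo-4-(prop-2-enyloxy)benzoate | COC(=O)c1cc(I)c(OCC=C)c(COCc2ccccc2)c1OCc1ccccc1 | intermediate
7 | arylmagnesium chloride from 6 (MgCl in place of iodine) | COC(=O)c1cc([Mg]Cl)c(OCC=C)c(COCc2ccccc2)c1OCc1ccccc1 | intermediate (not isolated)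
8 | dimethyl arylboronate from 7 (B(OMe)2 at C5) | COC(=O)c1cc(B(OC)OC)c(OCC=C)c(COCc2ccccc2)c1OCc1ccccc1 | intermediate (not isolated)
9 | methyl 2-(benzyloxy)-3-[(benzyloxy)methyl]-5-hydroxy-4-(prop-2-enyloxy)benzoate | COC(=O)c1cc(O)c(OCC=C)c(COCc2ccccc2)c1OCc1ccccc1 | intermediate
10 | methyl 2-(benzyloxy)-3-[(benzyloxy)methyl]-6-formyl-5-hydroxy-4-(prop-2-enyloxy)benzoate | COC(=O)c1c(C=O)c(O)c(OCC=C)c(COCc2ccccc2)c1OCc1ccccc1 | intermediate
11 | acetaldehyde | CC=O | starting material
12 | 1,1-dibromoprop-1-ene | CC=C(Br)Br | intermediate
13 | methyl 2-(benzyloxy)-3-[(benzyloxy)methyl]-5-{[(1Z)-1-bromoprop-1-enyl]oxy}-6-formyl-4-(prop-2-enyloxy)benzoate | COC(=O)c1c(C=O)c(O/C(Br)=C/C)c(OCC=C)c(COCc2ccccc2)c1OCc1ccccc1 | intermediate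
14 | racemic 7-(benzyloxy)-6-[(benzyloxy)methyl]-4-{[(1Z)-1-bromoprop-1-enyl]oxy}-3-hydroxy-5-(prop-2-enyloxy)-2-benzofuran-1(3H)-one | C/C=C(\Br)Oc1c(OCC=C)c(COCc2ccccc2)c(OCc2ccccc2)c2c1C(O)OC2=O | intermediate
15 | (S)-1-phenylethanol | C[C@H](O)c1ccccc1 | starting material
16 | 3-[(1S)-1-phenylethoxy] acetal of 14, both C3 epimers (C3 left unspecified) | C/C=C(\Br)Oc1c(OCC=C)c(COCc2ccccc2)c(OCc2ccccc2)c2c1C(O[C@@H](C)c1ccccc1)OC2=O | intermediate
17 | (3R)-7-(benzyloxy)-6-[(benzyloxy)methyl]-3-[(1S)-1-phenylethoxy]-5-(prop-2-enyloxy)-4-(prop-1-ynyloxy)-2-benzofuran-1(3H)-one | CC#COc1c(OCC=C)c(COCc2ccccc2)c(OCc2ccccc2)c2c1[C@H](O[C@@H](C)c1ccccc1)OC2=O | intermediate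
18 | (3R)-7-(benzyloxy)-6-[(benzyloxy)methyl]-5-hydroxy-3-[(1S)-1-phenylethoxy]-4-(prop-1-ynyloxy)-2-benzofuran-1(3H)-one | CC#COc1c(O)c(COCc2ccccc2)c(OCc2ccccc2)c2c1[C@H](O[C@@H](C)c1ccccc1)OC2=O | intermediate
19 | but-2-ynoic acid | CC#CC(=O)O | starting material
20 | (3R)-7-(benzyloxy)-6-[(benzyloxy)methyl]-1-oxo-3-[(1S)-1-phenylethoxy]-4-(prop-1-ynyloxy)-1,3-dihydro-2-benzofuran-5-yl but-2-ynoate | CC#COc1c(OC(=O)C#CC)c(COCc2ccccc2)c(OCc2ccccc2)c2c1[C@H](O[C@@H](C)c1ccccc1)OC2=O | intermediate
21 | chloroacetaldehyde dimethyl acetal | COC(CCl)OC | starting material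
22 | sodium methoxyethynide | [Na+].[C-]#COC | intermediate (not isolated)
23 | methoxyethyne | COC#C | intermediate
24 | protected depsidone: benzyl ether of the ring B phenol, benzyl ether of the hydroxymethyl group, R acetal with the (S)-1-phenylethyl group | COc1cc(C)c2c(c1C)Oc1c(c(COCc4ccccc4)c(OCc4ccccc4)c3c1[C@H](O[C@@H](C)c1ccccc1)OC3=O)OC2=O | intermediate
25 | CNP0321962.1, R lactol | COc1cc(C)c2c(c1C)Oc1c(c(CO)c(O)c3c1[C@H](O)OC3=O)OC2=O | target

**Step count**
Total: 17 steps (15 on the main line, one each for 12 and 23).
Longest linear sequence: 15 steps, from 1 to 25 through steps 1–7, 9–14, 16 and 17.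

**Steps most likely to fail**

Step 16 (proposed new method). The five-atom tether may resist closure of the seven-membered metallacycle, so that methoxyethyne homotrimerises or the diyne oligomerises. The orientation of methoxyethyne also rests on electronic bias alone, since both flanking carbons carry methyl groups.
Fallback (known chemistry, classical ether-then-lactone assembly), setting out from 6 and returning at 24: commercial methyl 2,4-dihydroxy-3,6-dimethylbenzoate is 4-O-methylated (MeI, K2CO3) to methyl 2-hydroxy-4-methoxy-3,6-dimethylbenzoate F1. This is saponified (KOH, DMSO/H2O) to 2-hydroxy-4-methoxy-3,6-dimethylbenzoic acid F2, which is re-esterified (allyl bromide, KHCO3) to allyl 2-hydroxy-4-methoxy-3,6-dimethylbenzoate F3. Ullmann condensation of aryl iodide 6 with the phenol (CuI, N,N-dimethylglycine, Cs2CO3, dioxane, 100 °C) should give the diaryl ether diester F4. Ester-directed magnesiation of the only ring B C–H (TMPMgCl·LiCl, THF, −20 °C) and a DMF quench would give the diaryl ether aldehyde F5. LiOH should open only the formyl-activated methyl ester, and acidification would give the diaryl ether lactol F6. Treatment with 15 and PPTS gives the diaryl ether acetal F7 as both C3 epimers. Pd(PPh3)4 with N-methylaniline removes the allyl ether and the allyl ester together, giving the seco hydroxy acid F8. Yamaguchi lactonisation (2,4,6-trichlorobenzoyl chloride, Et3N, then DMAP, toluene) closes ring C, and chromatography separates 24 from the 3S epimer of the protected depsidone F9.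

Step 9. Vinylation may stall because the phenoxide is chelated to the ortho formyl group, hindered on both sides and electron-poor, and the dibromoalkene may decompose at 110 °C.
Fallback, setting out from 10 and returning at 16: the order is changed so that an electron-richer phenol is coupled. LiOH then acid converts 10 into the phenolic lactol 5-(allyloxy)-7-(benzyloxy)-6-[(benzyloxy)methyl]-3,4-dihydroxy-2-benzofuran-1(3H)-one F10. 15 with PPTS gives the phenolic acetal F11 as both C3 epimers. Interconversion of these epimers through the phenoxide is harmless, because separation comes only in step 12. The CuI/2,2'-bipyridine/K3PO4 coupling with 12 is then run on this acetal and gives 16.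

Step 17. The hindered 1-phenylethyl acetal may outlast the benzyl ethers, and forcing the hydrogenolysis may start to reduce the benzylic lactol or hydroxymethyl C–O bonds.
Fallback, setting out from 24 and returning at 25: hydrogenolysis is stopped once both benzyl ethers are gone, giving the acetal diol F12. Mild aqueous acid (AcOH/THF/H2O) hydrolyses the acetal to the racemic lactol F13. Preparative chromatography on a chiral stationary phase with a neutral eluent then gives 25, so the configuration comes from chromatographic resolution instead of the auxiliary.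

**Further compounds**
F1 | step 16 | methyl 2-hydroxy-4-methoxy-3,6-dimethylbenzoate | COc1cc(C)c(C(=O)OC)c(O)c1C
F2 | step 16 | 2-hydroxy-4-methoxy-3,6-dimethylbenzoic acid | COc1cc(C)c(C(=O)O)c(O)c1C
F3 | step 16 | allyl 2-hydroxy-4-methoxy-3,6-dimethylbenzoate | COc1cc(C)c(C(=O)OCC=C)c(O)c1C
F4 | step 16 | diaryl ether diester (ring B C5 oxygen bonded to ring A; methyl ester on ring B, allyl ester on ring A) | COC(=O)c1cc(Oc2c(C)c(OC)cc(C)c2C(=O)OCC=C)c(OCC=C)c(COCc2ccccc2)c1OCc1ccccc1
F5 | step 16 | diaryl ether aldehyde (6-formyl derivative of F4) | COC(=O)c1c(C=O)c(Oc2c(C)c(OC)cc(C)c2C(=O)OCC=C)c(OCC=C)c(COCc2ccccc2)c1OCc1ccccc1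
F6 | step 16 | diaryl ether lactol (racemic 3-hydroxyphthalide, allyl ester and allyl ether intact) | C=CCOC(=O)c1c(C)cc(OC)c(C)c1Oc1c(OCC=C)c(COCc2ccccc2)c(OCc2ccccc2)c2c1C(O)OC2=O
F7 | step 16 | diaryl ether acetal with (S)-1-phenylethanol, both C3 epimers | C=CCOC(=O)c1c(C)cc(OC)c(C)c1Oc1c(OCC=C)c(COCc2ccccc2)c(OCc2ccccc2)c2c1C(O[C@@H](C)c1ccccc1)OC2=O
F8 | step 16 | seco hydroxy acid, both C3 epimers | OC(=O)c1c(C)cc(OC)c(C)c1Oc1c(O)c(COCc2ccccc2)c(OCc2ccccc2)c2c1C(O[C@@H](C)c1ccccc1)OC2=O
F9 | step 16 | 3S epimer of the protected depsidone 24 | COc1cc(C)c2c(c1C)Oc1c(c(COCc4ccccc4)c(OCc4ccccc4)c3c1[C@@H](O[C@@H](C)c1ccccc1)OC3=O)OC2=O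
F10 | step 9 | 5-(allyloxy)-7-(benzyloxy)-6-[(benzyloxy)methyl]-3,4-dihydroxy-2-benzofuran-1(3H)-one (racemic) | Oc1c(OCC=C)c(COCc2ccccc2)c(OCc2ccccc2)c2c1C(O)OC2=O
F11 | step 9 | 3-[(1S)-1-phenylethoxy] acetal of F10, both C3 epimers | Oc1c(OCC=C)c(COCc2ccccc2)c(OCc2ccccc2)c2c1C(O[C@@H](C)c1ccccc1)OC2=O
F12 | step 17 | acetal diol (24 without its two benzyl groups) | COc1cc(C)c2c(c1C)Oc1c(c(CO)c(O)c3c1[C@H](O[C@@H](C)c1ccccc1)OC3=O)OC2=O
F13 | step 17 | racemic lactol (racemate of 25) | COc1cc(C)c2c(c1C)Oc1c(c(CO)c(O)c3c1C(O)OC3=O)OC2=O
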